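## Structural features

The target is an isoflavone: a 5,7-dihydroxy-4H-chromen-4-one (rings A and C) joined through the C3–C1' bond to a resorcinol-type ring B. Ring B is fused at O–C2' and C3' to a 2H-pyran (ring D: O1'', C2'', C3''=C4''), so rings B and D form a 5-hydroxy-2H-chromene attached through its C8. The only stereocentre is C2'', a quaternary (S) carbon bearing methyl, hydroxymethyl, the ring oxygen and the vinyl carbon C3''. It has no stereogenic neighbour, so nothing can relay or correct its configuration. Fragile elements are the electron-rich styrene-type C3''=C4'' bond and the tertiary allylic aryl ether of ring D (acid, oxidants), the polyphenolic ring A, and the chromone C2 (base). The real difficulty is to place ring D on a 1,2,3,4-tetrasubstituted arene without ever breaking a bond at C2''; any passage through an ortho-quinone methide or a propargylic or allylic cation would racemise it. The key step uses the fact that C3' is the only unsubstituted carbon ortho to the C2' ether oxygen and lies between the C2' and C4' oxygens. An alkyne tethered through O1''–C2'' can therefore only be attacked by C3', which forms C3'–C4'' and closes ring D.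

## Logic of the disconnections

18 ⇒ 16 (through 17). Cut: O1–C2 and C2–C3 of ring C, together with the O–CH2OMe and O–CPh3 bonds of all protecting groups. C2 is a single formate-level carbon between an acidic methylene and a phenol oxygen, so an amide acetal can deliver it last. Ring C and five protecting groups disappear in one operation, leaving the open-chain 16. The forward step must condense at a hindered methylene and keep the acid stage short, because C3''=C4'' is acid-sensitive.

16 ⇒ 15 ⇒ 11 + 13 (through 14). Cut: the C3–C4 bond (benzylic carbon to carbonyl carbon), after a change of oxidation level at C4. This divides the molecule into a ring A piece and a ring B/D piece of similar size and makes the route convergent. 13 is taken at the aldehyde level deliberately. An aroyl chloride flanked by two alkoxymethyl ethers can be attacked by its own acetal oxygens, and zinc salts promote that reaction; the aldehyde is inert and costs only one later oxidation. The forward step needs a benzylic nucleophile, 14, made from the ionisation-prone 11 without homocoupling.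

11 ⇒ 10 ⇒ 9. No skeletal bond is cut; C–Cl goes back to C–OH and to CHO. The formyl carbon, the future C3, stays an aldehyde as long as possible because it is needed twice earlier: to activate the aryl fluoride and to block C1'. The forward steps must be non-acidic.

9 ⇒ 8 (key disconnection). Cut: C3'–C4''. Ring D opens to an aryl propargyl ether, and the quaternary centre becomes an isolated carbinol-type carbon that can be bought. The forward step must add an arene C–H across the alkyne without ionising C2''–O and without an ortho-quinone methide. The primary oxygen of 8 therefore carries a trityl group and not an alkoxymethyl group. A homopropargylic acetal can pass its alkoxy oxygen to a gold-activated alkyne (Petasis–Ferrier-type alkoxy transfer followed by Prins closure); a trityl ether cannot, and it leaves in the final acid step with the acetals.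

8 ⇒ 5 + 7. Cut: the C2'–O1'' aryl–oxygen bond. The alkyl–oxygen bond at C2'' is not the one formed, because substitution at a tertiary propargylic carbon would endanger the configuration; the tertiary alkoxide is the nucleophile and the arene the electrophile. The forward step needs fluoride ortho to the formyl acceptor, a group on the primary oxygen of 5 that cannot migrate to the neighbouring alkoxide (an ether, not a silyl group or ester), and only one equivalent of base, since 5 also has an acidic alkyne hydrogen.

7 ⇒ 6. Cut: the O–CH2OMe bond. A free phenoxide would shut down the substitution; the acetal is chosen because it leaves with the others at the end.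

5 ⇒ 4 ⇒ 3 ⇒ 2 ⇒ 1. Cut: the C3≡C4 bond of the alkyne (one-carbon homologation of an aldehyde), then the oxidation level and the C–OH bond made by epoxide opening, then O–CPh3. The stereocentre is traced to the chiral pool and never has to be created. The epoxide CH2 of 1 becomes the inner alkyne carbon and its hydroxymethyl group becomes the protected arm. The forward sequence must open the epoxide with hydroxide at CH2 only, so that no bond to the quaternary carbon breaks.

13 ⇒ 12. Cut: three O–CH2OMe bonds. Ring A is bought with all carbons and oxygens in place; the two hydrogen-bonded ortho hydroxyls must be alkylated completely.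

## Other disconnections considered

Alternative 1: The cut is through C3–C4 and O1–C2 of ring C in one operation, giving the ring-B arylacetaldehyde A2 (used as its morpholine enamine A3) and the triacetate acid chloride A4. In the forward step A3 is C-acylated at its β-carbon by A4 with Et3N; K2CO3 in methanol then removes the acetates, and the freed ortho-phenoxide adds to the enaminone and expels the amine to give A1.
- In its favour: C2 is already present in A2, the ring closes under weakly basic conditions that spare the chromene and the acetals, and A4 is a stable acid chloride.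
- Against it here: A2 is an enolisable, electron-rich arylacetaldehyde prone to self-condensation and oxidation. The β-carbon of A3 is flanked by an ortho-disubstituted ring and A4 is hindered on both sides, so N-acylation or acetyl transfer may compete. A1 still needs a separate acid deprotection.
- Structure: it solves ring C only. The quaternary centre and ring D still require other chemistry, and A2 would in practice be reached by homologating an 8-formylchromene of the kind of 9. It is an alternative endgame, not an alternative to the key step.
- Mechanism: it is the equal of the chosen plan, since both close ring C by addition–elimination on an enaminone (17 in the chosen route).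
- Step economy: it is the better. From the formylchromene stage it needs about four operations against five, and it avoids the labile benzylic chloride and the organozinc. The chosen plan is the better on the reliability of each C–C bond formation.

Alternative 2: The cut is through C1'–C2', C2'–C3' and C4'–C5', so ring B is built from the chromonyl diazo enone A6 and the siloxyalkyne A7, which carries the epoxide. In the forward step, irradiation of A6 (Wolff rearrangement) and heating with A7 lead through a pericyclic cascade ([2+2], four-electron opening, six-electron closure, tautomerisation) to phenol A5.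
- In its favour: the substitution pattern of ring B is written into the annulation, with the ketene carbon becoming C2'–OH, the siloxy carbon C4' and the alkyne substituent landing on C3'. The two ring-B oxygens emerge differentiated. The C3–C1' bond exists from the start, so no deoxybenzoin chemistry is needed.
- Against it here: it needs diazo handling and ultraviolet irradiation of a chromone that itself absorbs. A free phenol is generated hot next to an epoxide and a silyl ether. A7 is a hydrolytically labile ynol ether that takes several steps.
- Structure: ring D must still be closed after A5 by phenol attack at the tertiary epoxide carbon, and the saturated ring must then be dehydrogenated.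
- Mechanism: that ring closure is a substitution with inversion at the stereocentre itself, where partial ionisation would erode the configuration. The chosen plan never breaks a bond at C2'' and is the better here.
- Where it is the better: regiochemical programming of ring B and the absence of an acidic ring-C closure.
- Step economy and simplicity: the chosen plan is the better, because the required ring-B pattern is bought in 6 and C3' is the only site that can react.

Alternative 3: The cut is through C4a–C5 of ring A, which is folded from the pyrone A9. In the forward step Mg(OMe)2 in methanol opens A9 to the chelated triketo ester A10, whose doubly activated methylene condenses with the ester carbonyl (Claisen) to give A8.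
- In its favour: the three ring-A oxygens never need protection. The conditions are mild, basic and chelation-controlled, and tolerate the acetals and the chromene. A8 is the free trihydroxy deoxybenzoin that classical formylative annulation accepts.
- Against it here: ring A is the cheapest part of the molecule (commercial as 12). A9 must be made by acylating a pyrone dianion with a ring-B arylacetic acid derivative, which itself needs homologation of the ring-B aldehyde. A10 can also close by aldol condensation to a resorcylate-type ring or re-lactonise, and it has a further acidic benzylic methylene. Ring C closure and deprotection still follow.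
- Structure: on the main difficulty it is only the equal of the chosen plan, since it leaves the stereocentre and ring D untouched and needs the same chromene.
- Mechanism: the Claisen-versus-aldol ambiguity contrasts with the unambiguous carbonyl addition and oxidation of the chosen plan.
- Where it is the better: protecting-group economy on ring A.
- Step economy: the chosen plan is the better.

Key step: step 7

Remark: both enantiomers of 2-methylglycidol are commercial. Because the epoxide CH2 of 1 becomes the alkyne carbon and its hydroxymethyl group becomes the trityloxymethyl arm, the (R) enantiomer leads to the (S) ether; the changes of descriptor between 1 and 5 reflect CIP priorities only, not inversions.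

Step 1
Reactants: 1 [(2R)-2-methyloxiran-2-yl]methanol
Product: 2 (2S)-2-methyl-2-[(triphenylmethoxy)methyl]oxirane
Conditions: TrCl, Et3N, DMAP (cat.), CH2Cl2, 0 °C → rt
Reagents that add atoms: trityl chloride, ClC(c1ccccc1)(c1ccccc1)c1ccccc1
Why: O-tritylation of the only hydroxyl; the epoxide and the stereocentre are untouched, and the bulky non-acetal ether is inert to base and can neither migrate in step 6 nor deliver an oxygen to the alkyne in step 7.

Step 2
Reactants: 2 (2S)-2-methyl-2-[(triphenylmethoxy)methyl]oxirane
Product: 3 (2S)-2-methyl-3-(triphenylmethoxy)propane-1,2-diol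
Conditions: KOH, DMSO/H2O (4:1), 90 °C
Reagents that add atoms: water (as hydroxide), O
Why: Base-mediated epoxide hydrolysis: hydroxide attacks the unsubstituted epoxide carbon in an SN2 step, so the C–O bond of the quaternary carbon is never broken and the configuration is kept. Acid is avoided because it would direct water to the tertiary carbon and cleave the trityl ether.

Step 3
Reactants: 3 (2S)-2-methyl-3-(triphenylmethoxy)propane-1,2-diol
Product: 4 (2R)-2-hydroxy-2-methyl-3-(triphenylmethoxy)propanal
Conditions: SO3·pyridine, DMSO, i-Pr2NEt, CH2Cl2, 0 °C
Reagents that add atoms: none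
Why: Parikh–Doering oxidation takes the primary hydroxyl to the aldehyde; the tertiary hydroxyl cannot be oxidised and the α-carbon has no hydrogen, so epimerisation is impossible. Crude 4 is used cold to forestall dimerisation or an α-ketol shift.

Step 4
Reactants: 4 (2R)-2-hydroxy-2-methyl-3-(triphenylmethoxy)propanal
Product: 5 (2S)-2-methyl-1-(triphenylmethoxy)but-3-yn-2-ol
Conditions: dimethyl (1-diazo-2-oxopropyl)phosphonate, K2CO3, MeOH, 0 °C → rt
Reagents that add atoms: dimethyl (1-diazo-2-oxopropyl)phosphonate, COP(=O)(OC)C(=[N+]=[N-])C(C)=O
Why: Ohira–Bestmann alkynylation (Seyferth–Gilbert homologation): the diazophosphonate anion adds to the aldehyde, loss of phosphate and N2 gives an alkylidene carbene, and its 1,2-hydrogen shift delivers the terminal alkyne. The carbonate base tolerates the free tertiary hydroxyl and no bond at the stereocentre is involved.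

Step 5
Reactants: 6 2-fluoro-4-hydroxybenzaldehyde
Product: 7 2-fluoro-4-(methoxymethoxy)benzaldehyde
Conditions: MOMCl, i-Pr2NEt, CH2Cl2, 0 °C → rt
Reagents that add atoms: chloromethyl methyl ether, COCCl
Why: O-alkylation of the phenol (acetal protection), which would otherwise become a phenoxide and switch off the substitution of step 6. The carcinogenic reagent is best generated and used in solution.

Step 6
Reactants: 5 (2S)-2-methyl-1-(triphenylmethoxy)but-3-yn-2-ol; 7 2-fluoro-4-(methoxymethoxy)benzaldehyde
Product: 8 4-(methoxymethoxy)-2-{[(2S)-2-methyl-1-(triphenylmethoxy)but-3-yn-2-yl]oxy}benzaldehyde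
Conditions: KN(SiMe3)2 (1.0 equiv), THF, 0 °C; then 7, DMF, 0 °C → rt
Reagents that add atoms: none
Why: Nucleophilic aromatic substitution by addition–elimination: the tertiary potassium alkoxide attacks C2 of 7, the ortho-formyl group stabilises the Meisenheimer adduct, and fluoride leaves. The stereocentre reacts only through its oxygen, so its configuration is carried over unchanged, and the trityl ether cannot migrate to the alkoxide.

Step 7
Reactants: 8 4-(methoxymethoxy)-2-{[(2S)-2-methyl-1-(triphenylmethoxy)but-3-yn-2-yl]oxy}benzaldehyde
Product: 9 (2S)-5-(methoxymethoxy)-2-methyl-2-[(triphenylmethoxy)methyl]-2H-chromene-8-carbaldehyde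
Conditions: Ph3PAuNTf2 (5 mol%), 4 Å MS, CH2Cl2, rt → 40 °C
Reagents that add atoms: none
Why: Ph3PAuNTf2 provides a cationic monovalent gold centre that π-coordinates the terminal alkyne of 8. C3 of the arene (C3' of ring B), activated by its two ortho oxygens, attacks the terminal alkyne carbon anti to gold in a Friedel–Crafts sense; proton loss from the Wheland intermediate and protodeauration of the vinylgold species release 9 and the catalyst. The closest known reaction type is the gold-catalysed intramolecular hydroarylation (cycloisomerisation) of aryl propargyl ethers to 2H-chromenes. Ring D closes in the 6-endo-dig mode with formation of the C3'–C4'' bond. No stereocentre is created; C2'' is a bystander whose four bonds stay intact, whereas a thermal propargyl Claisen sequence would pass through an achiral ortho-quinone methide, and the electron-withdrawing CH2O arm also disfavours ionisation of the propargylic C–O bond. Regioselectivity is required (6-endo at C3, not 5-exo and not at C1); it is secured by the terminal alkyne, which presents its unsubstituted carbon to the arene, and by the formyl group occupying C1. Chemoselectivity against oxygen nucleophiles is also needed: the trityl ether has no second oxygen that can reach the alkyne, and the formyl oxygen could only close a seven-membered ring.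

Step 8
Reactants: 9 (2S)-5-(methoxymethoxy)-2-methyl-2-[(triphenylmethoxy)methyl]-2H-chromene-8-carbaldehyde
Product: 10 {(2S)-5-(methoxymethoxy)-2-methyl-2-[(triphenylmethoxy)methyl]-2H-chromen-8-yl}methanol
Conditions: NaBH4, MeOH/THF, 0 °C
Reagents that add atoms: none
Why: Hydride reduction of the aryl aldehyde; the chromene, the acetal and the trityl ether are inert to borohydride.

Step 9
Reactants: 10 {(2S)-5-(methoxymethoxy)-2-methyl-2-[(triphenylmethoxy)methyl]-2H-chromen-8-yl}methanol
Product: 11 (2S)-8-(chloromethyl)-5-(methoxymethoxy)-2-methyl-2-[(triphenylmethoxy)methyl]-2H-chromene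
Conditions: MsCl, Et3N, LiCl, THF, 0 °C → rt
Reagents that add atoms: lithium chloride, [Li+].[Cl-]
Why: Mesylation and in situ chloride displacement at an electron-rich benzylic carbon under basic conditions, which spare trityl, acetal and chromene. Crude 11 is carried on at once because 2,4-dioxygenated benzylic chlorides ionise easily.

Step 10
Reactants: 12 2,4,6-trihydroxybenzaldehyde
Product: 13 2,4,6-tris(methoxymethoxy)benzaldehyde
Conditions: NaH, MOMCl, DMF, 0 °C → rt
Reagents that add atoms: chloromethyl methyl ether, COCCl
Why: Threefold O-alkylation of the phenoxides (acetal protection). NaH is used because the two hydrogen-bonded ortho hydroxyls resist amine bases; the hard electrophile alkylates oxygen, not carbon.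

Step 11
Reactants: 11 (2S)-8-(chloromethyl)-5-(methoxymethoxy)-2-methyl-2-[(triphenylmethoxy)methyl]-2H-chromene; 13 2,4,6-tris(methoxymethoxy)benzaldehyde
Product: 15 2-{(2S)-5-(methoxymethoxy)-2-methyl-2-[(triphenylmethoxy)methyl]-2H-chromen-8-yl}-1-[2,4,6-tris(methoxymethoxy)phenyl]ethan-1-ol, via benzylic zinc chloride 14 (not isolated)
Conditions: Zn dust, LiCl, THF, 25 °C; then 13, MgCl2, THF, 0 → 25 °C; aq. NH4Cl
Reagents that add atoms: none
Why: LiCl-assisted oxidative insertion of zinc into the benzylic C–Cl bond, then 1,2-addition of the benzylic zinc chloride to the aldehyde (Barbier/Grignard-type addition, assisted by MgCl2 and by chelation to the ortho acetal oxygens). An aldehyde is the acceptor because an aroyl chloride between two acetal ethers would be attacked by its own acetal oxygens under zinc catalysis. The new carbinol centre forms without control and is removed in step 12.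

Step 12
Reactants: 15 2-{(2S)-5-(methoxymethoxy)-2-methyl-2-[(triphenylmethoxy)methyl]-2H-chromen-8-yl}-1-[2,4,6-tris(methoxymethoxy)phenyl]ethan-1-ol
Product: 16 2-{(2S)-5-(methoxymethoxy)-2-methyl-2-[(triphenylmethoxy)methyl]-2H-chromen-8-yl}-1-[2,4,6-tris(methoxymethoxy)phenyl]ethan-1-one
Conditions: Dess–Martin periodinane, NaHCO3, CH2Cl2, 0 °C → rt
Reagents that add atoms: none
Why: Dess–Martin oxidation of the secondary benzylic alcohol to the ketone under buffered conditions; it erases the uncontrolled carbinol centre and does not touch the chromene.

Step 13
Reactants: 16 2-{(2S)-5-(methoxymethoxy)-2-methyl-2-[(triphenylmethoxy)methyl]-2H-chromen-8-yl}-1-[2,4,6-tris(methoxymethoxy)phenyl]ethan-1-one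
Product: 18 5,7-dihydroxy-3-[(2S)-5-hydroxy-2-(hydroxymethyl)-2-methyl-2H-chromen-8-yl]-4H-chromen-4-one, via enaminone 17 (not isolated)
Conditions: Me2NCH(OMe)2, toluene, 90 °C; evaporate; then 3 M HCl, MeOH/THF, 45 °C
Reagents that add atoms: N,N-dimethylformamide dimethyl acetal, COC(OC)N(C)C
Why: Condensation of the doubly activated methylene with the amide acetal gives enaminone 17, which supplies C2. Acid then cleaves the acetals, the freed ortho-phenol of ring A adds to the enaminone β-carbon and dimethylamine is eliminated (6-endo addition–elimination closing ring C), while the trityl ether is solvolysed in the same pot. C2'' is not involved, so the (S) configuration from 1 is delivered to the target.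

Compound list

1 | [(2R)-2-methyloxiran-2-yl]methanol ((R)-2-methylglycidol) | C[C@@]1(CO)CO1 | starting material
2 | (2S)-2-methyl-2-[(triphenylmethoxy)methyl]oxirane | C[C@@]1(COC(c2ccccc2)(c2ccccc2)c2ccccc2)CO1 | intermediate
3 | (2S)-2-methyl-3-(triphenylmethoxy)propane-1,2-diol | C[C@@](O)(COC(c1ccccc1)(c1ccccc1)c1ccccc1)CO | intermediate
4 | (2R)-2-hydroxy-2-methyl-3-(triphenylmethoxy)propanal | C[C@@](O)(COC(c1ccccc1)(c1ccccc1)c1ccccc1)C=O | intermediate
5 | (2S)-2-methyl-1-(triphenylmethoxy)but-3-yn-2-ol | C[C@@](O)(COC(c1ccccc1)(c1ccccc1)c1ccccc1)C#C | intermediate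
6 | 2-fluoro-4-hydroxybenzaldehyde | O=Cc1ccc(O)cc1F | starting material
7 | 2-fluoro-4-(methoxymethoxy)benzaldehyde | COCOc1ccc(C=O)c(F)c1 | intermediate
8 | 4-(methoxymethoxy)-2-{[(2S)-2-methyl-1-(triphenylmethoxy)but-3-yn-2-yl]oxy}benzaldehyde | C[C@@](Oc1cc(OCOC)ccc1C=O)(COC(c1ccccc1)(c1ccccc1)c1ccccc1)C#C | intermediate
9 | (2S)-5-(methoxymethoxy)-2-methyl-2-[(triphenylmethoxy)methyl]-2H-chromene-8-carbaldehyde | C[C@@]1(COC(c2ccccc2)(c2ccccc2)c2ccccc2)C=Cc2c(OCOC)ccc(C=O)c2O1 | intermediate
10 | {(2S)-5-(methoxymethoxy)-2-methyl-2-[(triphenylmethoxy)methyl]-2H-chromen-8-yl}methanol | C[C@@]1(COC(c2ccccc2)(c2ccccc2)c2ccccc2)C=Cc2c(OCOC)ccc(CO)c2O1 | intermediate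
11 | (2S)-8-(chloromethyl)-5-(methoxymethoxy)-2-methyl-2-[(triphenylmethoxy)methyl]-2H-chromene | C[C@@]1(COC(c2ccccc2)(c2ccccc2)c2ccccc2)C=Cc2c(OCOC)ccc(CCl)c2O1 | intermediate
12 | 2,4,6-trihydroxybenzaldehyde | O=Cc1c(O)cc(O)cc1O | starting material
13 | 2,4,6-tris(methoxymethoxy)benzaldehyde | COCOc1cc(OCOC)c(C=O)c(OCOC)c1 | intermediate
14 | chlorido({(2S)-5-(methoxymethoxy)-2-methyl-2-[(triphenylmethoxy)methyl]-2H-chromen-8-yl}methyl)zinc, LiCl adduct in THF | C[C@@]1(COC(c2ccccc2)(c2ccccc2)c2ccccc2)C=Cc2c(OCOC)ccc(C[Zn]Cl)c2O1 | intermediate (not isolated)
15 | 2-{(2S)-5-(methoxymethoxy)-2-methyl-2-[(triphenylmethoxy)methyl]-2H-chromen-8-yl}-1-[2,4,6-tris(methoxymethoxy)phenyl]ethan-1-ol, both epimers at the carbinol carbon | C[C@@]1(COC(c2ccccc2)(c2ccccc2)c2ccccc2)C=Cc2c(OCOC)ccc(CC(O)c3c(OCOC)cc(OCOC)cc3OCOC)c2O1 | intermediate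
16 | 2-{(2S)-5-(methoxymethoxy)-2-methyl-2-[(triphenylmethoxy)methyl]-2H-chromen-8-yl}-1-[2,4,6-tris(methoxymethoxy)phenyl]ethan-1-one | C[C@@]1(COC(c2ccccc2)(c2ccccc2)c2ccccc2)C=Cc2c(OCOC)ccc(CC(=O)c3c(OCOC)cc(OCOC)cc3OCOC)c2O1 | intermediate
17 | (2E)-3-(dimethylamino)-2-{(2S)-5-(methoxymethoxy)-2-methyl-2-[(triphenylmethoxy)methyl]-2H-chromen-8-yl}-1-[2,4,6-tris(methoxymethoxy)phenyl]prop-2-en-1-one (E geometry assumed; it is erased on ring closure) | C[C@@]1(COC(c2ccccc2)(c2ccccc2)c2ccccc2)C=Cc2c(OCOC)ccc(/C(=C\N(C)C)C(=O)c3c(OCOC)cc(OCOC)cc3OCOC)c2O1 | intermediate (not isolated)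
18 | 5,7-dihydroxy-3-[(2S)-5-hydroxy-2-(hydroxymethyl)-2-methyl-2H-chromen-8-yl]-4H-chromen-4-one | C[C@@]1(CO)C=Cc2c(O)ccc(-c3coc4cc(O)cc(O)c4c3=O)c2O1 | target

Total step count: 13. Longest linear sequence: 11 steps (steps 1–4, 6–9, 11–13).

Least certain steps

Step 7 (key step). The formyl group lowers the nucleophilicity of the arene, so ring closure may be slow. Hydration of the gold-activated alkyne by adventitious water, or loss of the trityl group through the proton shuttled during rearomatisation, could then overtake the Friedel–Crafts closure. The fallback sets out from 8 and removes the deactivating carbonyl before the cyclisation. NaBH4 reduction of 8 should give the benzylic alcohol [4-(methoxymethoxy)-2-{[(2S)-2-methyl-1-(triphenylmethoxy)but-3-yn-2-yl]oxy}phenyl]methanol F1. Silylation (TBSCl, imidazole) should give its tert-butyldimethylsilyl ether F2. The same Ph3PAuNTf2-catalysed hydroarylation on this more electron-rich arene should give the chromene silyl ether F3, and Bu4NF would release 10, where the route is rejoined after step 8.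

Step 6. The tertiary alkoxide, or the acetylide in equilibrium with it, may add to the formyl group. This ties the aldehyde up as an electron-rich hemiacetal alkoxide, which slows the substitution, or leads to propargylic carbinols and hydride-transfer products. The fallback sets out from 5 and uses a nitrile as the activating group. Commercial 2-fluoro-4-hydroxybenzonitrile F4 would be protected as in step 5 to 2-fluoro-4-(methoxymethoxy)benzonitrile F5. The potassium alkoxide of 5 should displace its fluoride to give 4-(methoxymethoxy)-2-{[(2S)-2-methyl-1-(triphenylmethoxy)but-3-yn-2-yl]oxy}benzonitrile F6. Reduction with i-Bu2AlH at −78 °C and buffered aqueous hydrolysis of the aldimine would then give 8.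

Step 11. Zinc insertion into the very electron-rich benzylic chloride may be accompanied by Wurtz-type homocoupling, the chloride itself may ionise and self-alkylate before it is metallated, and the zinc reagent may add only slowly to the hindered, electron-rich 13. The fallback sets out from 10 and makes the benzylic carbon nucleophilic through a sulfone, so no halide is isolated. Mesylation of 10 and trapping with PhSO2Na in DMF should give the benzylic phenyl sulfone F7. Deprotonation with n-BuLi at −78 °C and addition to 13 should give the β-hydroxy sulfone F8. Dess–Martin oxidation would give the β-keto sulfone F9, and reductive desulfonylation with SmI2 in THF/MeOH at −78 °C would return the route to 16.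

Step 13. Condensation at the hindered methylene may be incomplete. In the acid stage, methanol may add to the electron-rich chromene double bond, or the double bond may oligomerise, or liberated formaldehyde equivalents may attack ring A, while the last acetals are cleaved. The fallback sets out from 16 and reverses the order, so that acid exposure is limited to what deprotection alone needs and ring C is closed under base. Brief methanolysis with HCl at room temperature should give the fully deprotected deoxybenzoin 2-[(2S)-5-hydroxy-2-(hydroxymethyl)-2-methyl-2H-chromen-8-yl]-1-(2,4,6-trihydroxyphenyl)ethan-1-one F10. Formylative annulation with triethyl orthoformate and catalytic morpholine at 80–100 °C would then give 18.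

Further compounds

F1 | step 7 | [4-(methoxymethoxy)-2-{[(2S)-2-methyl-1-(triphenylmethoxy)but-3-yn-2-yl]oxy}phenyl]methanol | C[C@@](Oc1cc(OCOC)ccc1CO)(COC(c1ccccc1)(c1ccccc1)c1ccccc1)C#C
F2 | step 7 | tert-butyl{[4-(methoxymethoxy)-2-{[(2S)-2-methyl-1-(triphenylmethoxy)but-3-yn-2-yl]oxy}phenyl]methoxy}dimethylsilane | C[C@@](Oc1cc(OCOC)ccc1CO[Si](C)(C)C(C)(C)C)(COC(c1ccccc1)(c1ccccc1)c1ccccc1)C#C
F3 | step 7 | tert-butyl({(2S)-5-(methoxymethoxy)-2-methyl-2-[(triphenylmethoxy)methyl]-2H-chromen-8-yl}methoxy)dimethylsilane | C[C@@]1(COC(c2ccccc2)(c2ccccc2)c2ccccc2)C=Cc2c(OCOC)ccc(CO[Si](C)(C)C(C)(C)C)c2O1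
F4 | step 6 | 2-fluoro-4-hydroxybenzonitrile | N#Cc1ccc(O)cc1F
F5 | step 6 | 2-fluoro-4-(methoxymethoxy)benzonitrile | COCOc1ccc(C#N)c(F)c1
F6 | step 6 | 4-(methoxymethoxy)-2-{[(2S)-2-methyl-1-(triphenylmethoxy)but-3-yn-2-yl]oxy}benzonitrile | C[C@@](Oc1cc(OCOC)ccc1C#N)(COC(c1ccccc1)(c1ccccc1)c1ccccc1)C#C
F7 | step 11 | (2S)-8-[(benzenesulfonyl)methyl]-5-(methoxymethoxy)-2-methyl-2-[(triphenylmethoxy)methyl]-2H-chromene | C[C@@]1(COC(c2ccccc2)(c2ccccc2)c2ccccc2)C=Cc2c(OCOC)ccc(CS(=O)(=O)c3ccccc3)c2O1
F8 | step 11 | 2-(benzenesulfonyl)-2-{(2S)-5-(methoxymethoxy)-2-methyl-2-[(triphenylmethoxy)methyl]-2H-chromen-8-yl}-1-[2,4,6-tris(methoxymethoxy)phenyl]ethan-1-ol (diastereomer mixture) | C[C@@]1(COC(c2ccccc2)(c2ccccc2)c2ccccc2)C=Cc2c(OCOC)ccc(C(C(O)c3c(OCOC)cc(OCOC)cc3OCOC)S(=O)(=O)c3ccccc3)c2O1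
F9 | step 11 | 2-(benzenesulfonyl)-2-{(2S)-5-(methoxymethoxy)-2-methyl-2-[(triphenylmethoxy)methyl]-2H-chromen-8-yl}-1-[2,4,6-tris(methoxymethoxy)phenyl]ethan-1-one | C[C@@]1(COC(c2ccccc2)(c2ccccc2)c2ccccc2)C=Cc2c(OCOC)ccc(C(C(=O)c3c(OCOC)cc(OCOC)cc3OCOC)S(=O)(=O)c3ccccc3)c2O1
F10 | step 13 | 2-[(2S)-5-hydroxy-2-(hydroxymethyl)-2-methyl-2H-chromen-8-yl]-1-(2,4,6-trihydroxyphenyl)ethan-1-one | C[C@@]1(CO)C=Cc2c(O)ccc(CC(=O)c3c(O)cc(O)cc3O)c2O1
A1 | alternative 1 | 5,7-dihydroxy-3-[(2S)-5-(methoxymethoxy)-2-[(methoxymethoxy)methyl]-2-methyl-2H-chromen-8-yl]-4H-chromen-4-one | C[C@@]1(COCOC)C=Cc2c(OCOC)ccc(-c3coc4cc(O)cc(O)c4c3=O)c2O1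
A2 | alternative 1 | 2-[(2S)-5-(methoxymethoxy)-2-[(methoxymethoxy)methyl]-2-methyl-2H-chromen-8-yl]acetaldehyde | C[C@@]1(COCOC)C=Cc2c(OCOC)ccc(CC=O)c2O1
A3 | alternative 1 | 4-{(E)-2-[(2S)-5-(methoxymethoxy)-2-[(methoxymethoxy)methyl]-2-methyl-2H-chromen-8-yl]ethenyl}morpholine | C[C@@]1(COCOC)C=Cc2c(OCOC)ccc(/C=C/N3CCOCC3)c2O1
A4 | alternative 1 | 2,4,6-tris(acetyloxy)benzoyl chloride | CC(=O)Oc1cc(OC(C)=O)c(C(Cl)=O)c(OC(C)=O)c1
A5 | alternative 2 | 3-{2-hydroxy-3-[2-((2R)-2-methyloxiran-2-yl)ethyl]-4-[tri(propan-2-yl)silyloxy]phenyl}-5,7-bis(methoxymethoxy)-4H-chromen-4-one | C[C@@]1(CCc2c(O)c(-c3coc4cc(OCOC)cc(OCOC)c4c3=O)ccc2O[Si](C(C)C)(C(C)C)C(C)C)CO1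
A6 | alternative 2 | 3-[(1E)-4-diazo-3-oxobut-1-en-1-yl]-5,7-bis(methoxymethoxy)-4H-chromen-4-one | [N-]=[N+]=CC(=O)/C=C/c1coc2cc(OCOC)cc(OCOC)c2c1=O
A7 | alternative 2 | (2R)-2-methyl-2-{4-[tri(propan-2-yl)silyloxy]but-3-yn-1-yl}oxirane | C[C@@]1(CCC#CO[Si](C(C)C)(C(C)C)C(C)C)CO1
A8 | alternative 3 | 2-[(2S)-5-(methoxymethoxy)-2-[(methoxymethoxy)methyl]-2-methyl-2H-chromen-8-yl]-1-(2,4,6-trihydroxyphenyl)ethan-1-one | C[C@@]1(COCOC)C=Cc2c(OCOC)ccc(CC(=O)c3c(O)cc(O)cc3O)c2O1
A9 | alternative 3 | 4-hydroxy-6-{3-[(2S)-5-(methoxymethoxy)-2-[(methoxymethoxy)methyl]-2-methyl-2H-chromen-8-yl]-2-oxopropyl}-2H-pyran-2-one | C[C@@]1(COCOC)C=Cc2c(OCOC)ccc(CC(=O)Cc3cc(O)cc(=O)o3)c2O1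
A10 | alternative 3 | methyl 8-[(2S)-5-(methoxymethoxy)-2-[(methoxymethoxy)methyl]-2-methyl-2H-chromen-8-yl]-3,5,7-trioxooctanoate | C[C@@]1(COCOC)C=Cc2c(OCOC)ccc(CC(=O)CC(=O)CC(=O)CC(=O)OC)c2O1
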